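## Retrosynthetic overview

1. Monotesone A is (2S)-5,7,3'-trihydroxy-4'-prenyloxyflavanone. The acid-labile prenyl ether is made last, by cross-metathesis of an allyl ether, after acid removal of three MOM ethers.
2. The strategy rests on ring A: oxygens at C5, C7 and C8a (O1), with the acyl carbon C4 bonded to C4a between the C5 oxygen and O1. This is the pattern left when a 3,5-dialkoxybenzyne takes an oxygen nucleophile at C1 and an acyl group at C2.
3. Ring C is disconnected at O1–C8a and C4–C4a. This gives an ortho-silylaryl triflate (aryne source, ring A) and the O-silylated (S)-β-hydroxy ester that carries ring B and the C2 stereocenter.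
4. The stereocenter comes from asymmetric transfer hydrogenation of a β-keto ester, made by Claisen condensation from 3',4'-dihydroxyacetophenone. The aryne source comes from phloroglucinol by bis-MOM protection, ortho-bromination, retro-Brook silyl shift and triflation.
5. Rings A and B are bought as arenes; ring C is the only ring formed, in step 10.

Key step: step 10

Remark on the chemistry: the alkoxide enters the key step as its trimethylsilyl ether and is released by fluoride, so no O–H acid is present and the ethoxide leaving group ends on silicon instead of staying as a base that could open the flavanone to the chalcone.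

Remark on the chemistry: the β-keto ester is made from the acetophenone by Claisen condensation, because Lewis-acid homologation of an electron-rich benzaldehyde with ethyl diazoacetate is prone to aryl migration.

## Route

Step 1
Reactants: 1 phloroglucinol
Product: 2 3,5-bis(methoxymethoxy)phenol
Conditions: MOMCl (2.0 equiv), i-Pr2NEt (2.2 equiv), DMF, 0 °C to 23 °C
Reagents that add atoms: chloromethyl methyl ether (MOMCl), COCCl
Why: O-alkylation of the phenol with an α-chloro ether (Williamson type); because 1 is threefold symmetric only the degree of alkylation has to be controlled, and the bis-ether is separated from the mono- and tris-ethers by chromatography.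

Step 2
Reactants: 2 3,5-bis(methoxymethoxy)phenol
Product: 3 2-bromo-3,5-bis(methoxymethoxy)phenol
Conditions: NBS (1.0 equiv), CH2Cl2, −78 °C
Reagents that add atoms: N-bromosuccinimide, O=C1CCC(=O)N1Br
Why: Electrophilic aromatic bromination; in a non-polar solvent at low temperature the hydrogen-bonded reagent should deliver bromine ortho to the free hydroxyl, which is also the less hindered of the two activated sites, as is known for 3,5-dialkoxyphenols.

Step 3
Reactants: 3 2-bromo-3,5-bis(methoxymethoxy)phenol
Product: 4 [2-bromo-3,5-bis(methoxymethoxy)phenoxy]trimethylsilane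
Conditions: (Me3Si)2NH, THF, 70 °C; evaporation of volatiles
Reagents that add atoms: hexamethyldisilazane, C[Si](C)(C)N[Si](C)(C)C
Why: O-silylation of a phenol with hexamethyldisilazane gives the aryl silyl ether with ammonia as the only by-product and sets up the silyl shift of step 4.

Step 4
Reactants: 4 [2-bromo-3,5-bis(methoxymethoxy)phenoxy]trimethylsilane
Product: 7 3,5-bis(methoxymethoxy)-2-(trimethylsilyl)phenyl trifluoromethanesulfonate, via aryllithium 5 (not isolated), via lithium phenoxide 6 (not isolated)
Conditions: n-BuLi (1.1 equiv), THF, −100 °C to −78 °C; then Tf2O (1.2 equiv), −78 °C to 0 °C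
Reagents that add atoms: trifluoromethanesulfonic anhydride, O=S(=O)(OS(=O)(=O)C(F)(F)F)C(F)(F)F
Why: Bromine–lithium exchange gives aryllithium 5, which undergoes the anionic 1,3-shift of silicon from oxygen to carbon (retro-Brook rearrangement) to phenoxide 6, and this is triflated in the same flask; it is the standard route to ortho-silylaryl triflates.

Step 5
Reactants: 8 3',4'-dihydroxyacetophenone
Product: 9 1-[4-(allyloxy)-3-hydroxyphenyl]ethan-1-one
Conditions: allyl bromide (1.0 equiv), K2CO3 (1.0 equiv), DMF, 23 °C
Reagents that add atoms: allyl bromide, C=CCBr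
Why: Williamson etherification; the 4-hydroxyl, para to the acetyl group, is the more acidic phenol, so with one equivalent of base its phenoxide is formed and alkylated selectively.

Step 6
Reactants: 9 1-[4-(allyloxy)-3-hydroxyphenyl]ethan-1-one
Product: 10 1-[4-(allyloxy)-3-(methoxymethoxy)phenyl]ethan-1-one
Conditions: MOMCl (1.3 equiv), i-Pr2NEt (1.5 equiv), CH2Cl2, 0 °C to 23 °C
Reagents that add atoms: chloromethyl methyl ether (MOMCl), COCCl
Why: Standard O-alkylation of the remaining phenol to its MOM ether, a group that is stable to the bases, the hydride transfer and the fluoride used later.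

Step 7
Reactants: 10 1-[4-(allyloxy)-3-(methoxymethoxy)phenyl]ethan-1-one
Product: 12 ethyl 3-[4-(allyloxy)-3-(methoxymethoxy)phenyl]-3-oxopropanoate, via sodium enolate 11 (not isolated)
Conditions: NaH (2.2 equiv), (EtO)2CO (3 equiv), THF, reflux; then AcOH, H2O, 0 °C
Reagents that add atoms: diethyl carbonate, CCOC(=O)OCC
Why: Crossed Claisen condensation: the ketone enolate is acylated by diethyl carbonate and the equilibrium is pulled through by deprotonation to the stabilised enolate 11, which acid releases as 12.

Step 8
Reactants: 12 ethyl 3-[4-(allyloxy)-3-(methoxymethoxy)phenyl]-3-oxopropanoate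
Product: 13 ethyl (3S)-3-[4-(allyloxy)-3-(methoxymethoxy)phenyl]-3-hydroxypropanoate
Conditions: RuCl[(S,S)-TsDPEN](p-cymene) (1 mol %), HCO2H/Et3N (5:2), 40 °C
Reagents that add atoms: none
Why: Noyori–Ikariya asymmetric transfer hydrogenation: hydride and proton pass to the aryl ketone in an outer-sphere six-membered transition state in which the CH–π contact between the p-cymene ligand and ring B fixes the exposed face, so the (S,S)-diamine should give the S carbinol as it does for aryl methyl ketones, and the allyl ether is not reduced.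

Step 9
Reactants: 13 ethyl (3S)-3-[4-(allyloxy)-3-(methoxymethoxy)phenyl]-3-hydroxypropanoate
Product: 14 ethyl (3S)-3-[4-(allyloxy)-3-(methoxymethoxy)phenyl]-3-[(trimethylsilyl)oxy]propanoate
Conditions: TMSCl (1.2 equiv), imidazole (1.5 equiv), CH2Cl2, 0 °C; non-aqueous work-up
Reagents that add atoms: chlorotrimethylsilane, C[Si](C)(C)Cl
Why: Standard O-silylation of a secondary alcohol with a silyl chloride and imidazole; the silyl ether carries the alkoxide into step 10 without an O–H proton and without a metal base.

Step 10
Reactants: 14 ethyl (3S)-3-[4-(allyloxy)-3-(methoxymethoxy)phenyl]-3-[(trimethylsilyl)oxy]propanoate (1.2 equiv); 7 3,5-bis(methoxymethoxy)-2-(trimethylsilyl)phenyl trifluoromethanesulfonate (1.0 equiv)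
Product: 18 (2S)-2-[4-(allyloxy)-3-(methoxymethoxy)phenyl]-5,7-bis(methoxymethoxy)chroman-4-one, via ammonium alkoxide 15 (not isolated), via 3,5-bis(methoxymethoxy)benzyne 16 (not isolated), via aryl anion 17 (not isolated)
Conditions: Bu4N[Ph3SiF2] (TBAT, 1.0 equiv, slow addition), THF, 0 °C to 23 °C; AcOH quench at 0 °C
Reagents that add atoms: none
Why: Proposed new method: fluoride removes the O-silyl group of 14 and the C-silyl group of 7, so alkoxide 15 and aryne 16 meet under aprotic conditions; 15 adds at the aryne carbon remote from the flanking MOM ether (O1–C8a), which places aryl anion 17 on the carbon next to that oxygen, and 17 attacks the ester carbonyl and expels ethoxide (C4–C4a). The closest known reactions are the fluoride-mediated annulation of arynes with methyl salicylates to xanthones and the acyl-alkylation of arynes with β-keto esters; here an aliphatic alkoxide takes the place of the phenoxide. Ring C closes by 6-exo-trig addition of the aryl anion to the ester, followed by loss of ethoxide. No stereocenter is formed, and the carbinol carbon keeps its S configuration because only its oxygen reacts. The regioselectivity needed is secured by the C3 oxygen of 16, which distorts the aryne and inductively stabilises the anion beside it, and acyl capture should outrun protonation because no O–H or N–H acid is present. The ethoxide set free is silylated by 14 or by 7 (which releases more alkoxide or aryne), so with fluoride limiting no base should remain to open the flavanone to the chalcone by E1cB and erase C2.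

Step 11
Reactants: 18 (2S)-2-[4-(allyloxy)-3-(methoxymethoxy)phenyl]-5,7-bis(methoxymethoxy)chroman-4-one
Product: 19 (2S)-2-[4-(allyloxy)-3-hydroxyphenyl]-5,7-dihydroxychroman-4-one
Conditions: HCl (3 M aq)/MeOH (1:4), 50 °C
Reagents that add atoms: none
Why: Acid-catalysed acetal exchange with methanol cleaves the three aryl MOM ethers while the allyl aryl ether and the ketone are inert, and C2 is expected to hold because flavanones lose configuration by base-induced ring opening and not in dilute acid at this temperature.

Step 12
Reactants: 19 (2S)-2-[4-(allyloxy)-3-hydroxyphenyl]-5,7-dihydroxychroman-4-one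
Product: 20 Monotesone A, (2S)-5,7-dihydroxy-2-{3-hydroxy-4-[(3-methylbut-2-en-1-yl)oxy]phenyl}chroman-4-one
Conditions: second-generation Grubbs catalyst RuCl2(H2IMes)(PCy3)(=CHPh) (5 mol %), 2-methyl-2-butene/CH2Cl2 (1:1), 35 °C, sealed tube
Reagents that add atoms: 2-methyl-2-butene, CC=C(C)C
Why: Olefin cross-metathesis: the terminal allyl alkene exchanges its methylidene end for the isopropylidene of 2-methyl-2-butene, used in excess so that propene is lost and homodimerisation is suppressed, and the ruthenium carbene tolerates free phenols and the ketone and does not touch C2.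

## Compound list

1 | phloroglucinol | Oc1cc(O)cc(O)c1 | starting material
2 | 3,5-bis(methoxymethoxy)phenol | COCOc1cc(O)cc(OCOC)c1 | intermediate
3 | 2-bromo-3,5-bis(methoxymethoxy)phenol | COCOc1cc(O)c(Br)c(OCOC)c1 | intermediate
4 | [2-bromo-3,5-bis(methoxymethoxy)phenoxy]trimethylsilane | COCOc1cc(O[Si](C)(C)C)c(Br)c(OCOC)c1 | intermediate
5 | [2-lithio-3,5-bis(methoxymethoxy)phenoxy]trimethylsilane (aryllithium) | COCOc1cc(O[Si](C)(C)C)c([Li])c(OCOC)c1 | intermediate
6 | lithium 3,5-bis(methoxymethoxy)-2-(trimethylsilyl)phenoxide | COCOc1cc([O-])c([Si](C)(C)C)c(OCOC)c1.[Li+] | intermediate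
7 | 3,5-bis(methoxymethoxy)-2-(trimethylsilyl)phenyl trifluoromethanesulfonate | COCOc1cc(OCOC)c([Si](C)(C)C)c(OS(=O)(=O)C(F)(F)F)c1 | intermediate
8 | 3',4'-dihydroxyacetophenone | CC(=O)c1ccc(O)c(O)c1 | starting material
9 | 1-[4-(allyloxy)-3-hydroxyphenyl]ethan-1-one | C=CCOc1ccc(C(C)=O)cc1O | intermediate
10 | 1-[4-(allyloxy)-3-(methoxymethoxy)phenyl]ethan-1-one | C=CCOc1ccc(C(C)=O)cc1OCOC | intermediate
11 | sodium enolate of ethyl 3-[4-(allyloxy)-3-(methoxymethoxy)phenyl]-3-oxopropanoate | C=CCOc1ccc(C([O-])=CC(=O)OCC)cc1OCOC.[Na+] | intermediate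
12 | ethyl 3-[4-(allyloxy)-3-(methoxymethoxy)phenyl]-3-oxopropanoate | C=CCOc1ccc(C(=O)CC(=O)OCC)cc1OCOC | intermediate
13 | ethyl (3S)-3-[4-(allyloxy)-3-(methoxymethoxy)phenyl]-3-hydroxypropanoate | C=CCOc1ccc([C@@H](O)CC(=O)OCC)cc1OCOC | intermediate
14 | ethyl (3S)-3-[4-(allyloxy)-3-(methoxymethoxy)phenyl]-3-[(trimethylsilyl)oxy]propanoate | C=CCOc1ccc([C@@H](O[Si](C)(C)C)CC(=O)OCC)cc1OCOC | intermediate
15 | tetrabutylammonium (1S)-1-[4-(allyloxy)-3-(methoxymethoxy)phenyl]-3-ethoxy-3-oxopropan-1-olate | C=CCOc1ccc([C@@H]([O-])CC(=O)OCC)cc1OCOC.CCCC[N+](CCCC)(CCCC)CCCC | intermediate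
16 | 3,5-bis(methoxymethoxy)benzyne | COCOC1=CC(OCOC)=CC#C1 | intermediate
17 | tetrabutylammonium salt of the aryl anion: ethyl (3S)-3-[4-(allyloxy)-3-(methoxymethoxy)phenyl]-3-[3,5-bis(methoxymethoxy)phenoxy]propanoate carbanion at C2 of the phenoxy ring | C=CCOc1ccc([C@@H](Oc2cc(OCOC)cc(OCOC)[c-]2)CC(=O)OCC)cc1OCOC.CCCC[N+](CCCC)(CCCC)CCCC | intermediate
18 | (2S)-2-[4-(allyloxy)-3-(methoxymethoxy)phenyl]-5,7-bis(methoxymethoxy)chroman-4-one | C=CCOc1ccc([C@@H]2CC(=O)c3c(OCOC)cc(OCOC)cc3O2)cc1OCOC | intermediate
19 | (2S)-2-[4-(allyloxy)-3-hydroxyphenyl]-5,7-dihydroxychroman-4-one | C=CCOc1ccc([C@@H]2CC(=O)c3c(O)cc(O)cc3O2)cc1O | intermediate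
20 | Monotesone A | CC(C)=CCOc1ccc([C@@H]2CC(=O)c3c(O)cc(O)cc3O2)cc1O | target

## Step count

Total step count: 12. Longest linear sequence: 8 steps (steps 5 to 12); the aryne branch (steps 1 to 4) joins at step 10.

## Steps most likely to fail

**1. Step 10 (proposed new method).** Several processes could divert it:
- The aryl anion may be quenched by proton transfer (from C3–H of the adduct or from adventitious water) before it acylates; this leads to the open-chain aryl ether or, after β-elimination, to the cinnamate.
- The free alkoxide may undergo retro-aldol cleavage or elimination before it meets the aryne.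
- Residual base may open the flavanone to the chalcone by E1cB, with loss of configuration at C2.
- Fluoride or ethoxide may compete with the alkoxide for the aryne.

Fallback by known chemistry, setting out from 12 and 3 and returning at 18. Transfer hydrogenation of 12 with the enantiomeric catalyst RuCl[(R,R)-TsDPEN](p-cymene) in HCO2H/Et3N should give ethyl (3R)-3-[4-(allyloxy)-3-(methoxymethoxy)phenyl]-3-hydroxypropanoate F1 in place of 13. Mitsunobu etherification of F1 with bromophenol 3 (PPh3, DIAD, toluene, 0 °C) forms O1–C8a with inversion and should give ethyl (3S)-3-[4-(allyloxy)-3-(methoxymethoxy)phenyl]-3-[2-bromo-3,5-bis(methoxymethoxy)phenoxy]propanoate F2 as the aryl ether. Bromine–lithium exchange on F2 with n-BuLi (1.0 equiv) in THF at −100 °C gives the aryllithium ethyl (3S)-3-[4-(allyloxy)-3-(methoxymethoxy)phenyl]-3-[2-lithio-3,5-bis(methoxymethoxy)phenoxy]propanoate F3 without isolation. F3 then closes ring C by Parham cyclisation onto the ester (C4–C4a), and a cold AcOH quench returns 18. The enantiomeric purity of F2 and 18 would be checked by chiral HPLC, since an electron-rich benzylic carbinol can partly ionise in the Mitsunobu step.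

**2. Step 2.** Bromination may show poor site selectivity (attack at C4 between the two MOM ethers) or go on to dibromide on the very electron-rich ring.

Fallback by directed ortho-metalation, setting out from 2 and returning at 7 (compounds 3 to 6 are bypassed). Carbamoylation of 2 with isopropyl isocyanate (cat. Et3N, CH2Cl2) gives 3,5-bis(methoxymethoxy)phenyl N-isopropylcarbamate F4 as the carrier of the directing group. TBSOTf and TMEDA in Et2O convert F4 into 3,5-bis(methoxymethoxy)phenyl N-(tert-butyldimethylsilyl)-N-isopropylcarbamate F5 in the flask. n-BuLi/TMEDA at −78 °C lithiates F5 between the carbamate and a MOM ether to give 2-lithio-3,5-bis(methoxymethoxy)phenyl N-(tert-butyldimethylsilyl)-N-isopropylcarbamate F6 as the ortho-lithio species. TMSCl traps F6 as 3,5-bis(methoxymethoxy)-2-(trimethylsilyl)phenyl N-(tert-butyldimethylsilyl)-N-isopropylcarbamate F7 in the same flask. Aqueous work-up cleaves the N–Si bond of F7 and gives 3,5-bis(methoxymethoxy)-2-(trimethylsilyl)phenyl N-isopropylcarbamate F8 after chromatography. DBU/Et2NH in MeCN at 40 °C cleaves F8 to 3,5-bis(methoxymethoxy)-2-(trimethylsilyl)phenol F9 by way of the isocyanate, and PhNTf2 triflates F9 in the same flask to 7.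

**3. Step 11.** Acid may erode the C2 configuration through reversible ring opening (ionisation of the benzylic C2–O1 bond, helped by the para-alkoxy group of ring B), or the less labile MOM ethers may cleave incompletely and force harsher conditions.

Fallback by reversing the order of the end game, setting out from 18 and returning at 20 (19 is bypassed). Cross-metathesis of 18 with 2-methyl-2-butene (second-generation Grubbs catalyst RuCl2(H2IMes)(PCy3)(=CHPh), CH2Cl2, 35 °C) gives (2S)-5,7-bis(methoxymethoxy)-2-{3-(methoxymethoxy)-4-[(3-methylbut-2-en-1-yl)oxy]phenyl}chroman-4-one F10 with the prenyl ether already in place. TMSOTf/2,2'-bipyridyl in CH2Cl2 at 0 °C, a non-protic method for aryl MOM ethers, converts F10 into (2S)-2-{4-[(3-methylbut-2-en-1-yl)oxy]-3-[(trimethylsilyl)oxy]phenyl}-5,7-bis[(trimethylsilyl)oxy]chroman-4-one F11 as the tris(trimethylsilyl) ether of Monotesone A. Water on work-up hydrolyses F11 to 20 without exposing the prenyl ether to protic acid.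

## Further compounds

F1 | step 10 | ethyl (3R)-3-[4-(allyloxy)-3-(methoxymethoxy)phenyl]-3-hydroxypropanoate | C=CCOc1ccc([C@H](O)CC(=O)OCC)cc1OCOC
F2 | step 10 | ethyl (3S)-3-[4-(allyloxy)-3-(methoxymethoxy)phenyl]-3-[2-bromo-3,5-bis(methoxymethoxy)phenoxy]propanoate | C=CCOc1ccc([C@@H](Oc2cc(OCOC)cc(OCOC)c2Br)CC(=O)OCC)cc1OCOC
F3 | step 10 | ethyl (3S)-3-[4-(allyloxy)-3-(methoxymethoxy)phenyl]-3-[2-lithio-3,5-bis(methoxymethoxy)phenoxy]propanoate | C=CCOc1ccc([C@@H](Oc2cc(OCOC)cc(OCOC)c2[Li])CC(=O)OCC)cc1OCOC
F4 | step 2 | 3,5-bis(methoxymethoxy)phenyl N-isopropylcarbamate | COCOc1cc(OCOC)cc(OC(=O)NC(C)C)c1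
F5 | step 2 | 3,5-bis(methoxymethoxy)phenyl N-(tert-butyldimethylsilyl)-N-isopropylcarbamate | COCOc1cc(OCOC)cc(OC(=O)N(C(C)C)[Si](C)(C)C(C)(C)C)c1
F6 | step 2 | 2-lithio-3,5-bis(methoxymethoxy)phenyl N-(tert-butyldimethylsilyl)-N-isopropylcarbamate | COCOc1cc(OCOC)c([Li])c(OC(=O)N(C(C)C)[Si](C)(C)C(C)(C)C)c1
F7 | step 2 | 3,5-bis(methoxymethoxy)-2-(trimethylsilyl)phenyl N-(tert-butyldimethylsilyl)-N-isopropylcarbamate | COCOc1cc(OCOC)c([Si](C)(C)C)c(OC(=O)N(C(C)C)[Si](C)(C)C(C)(C)C)c1
F8 | step 2 | 3,5-bis(methoxymethoxy)-2-(trimethylsilyl)phenyl N-isopropylcarbamate | COCOc1cc(OCOC)c([Si](C)(C)C)c(OC(=O)NC(C)C)c1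
F9 | step 2 | 3,5-bis(methoxymethoxy)-2-(trimethylsilyl)phenol | COCOc1cc(OCOC)c([Si](C)(C)C)c(O)c1
F10 | step 11 | (2S)-5,7-bis(methoxymethoxy)-2-{3-(methoxymethoxy)-4-[(3-methylbut-2-en-1-yl)oxy]phenyl}chroman-4-one | CC(C)=CCOc1ccc([C@@H]2CC(=O)c3c(OCOC)cc(OCOC)cc3O2)cc1OCOC
F11 | step 11 | (2S)-2-{4-[(3-methylbut-2-en-1-yl)oxy]-3-[(trimethylsilyl)oxy]phenyl}-5,7-bis[(trimethylsilyl)oxy]chroman-4-one | CC(C)=CCOc1ccc([C@@H]2CC(=O)c3c(O[Si](C)(C)C)cc(O[Si](C)(C)C)cc3O2)cc1O[Si](C)(C)C
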